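A one-step world, substrate + partner → target, asks that [partner] speeds target and that lost substrate reappears as target.

| flask | substrate | partner | remark | time |
|---|---|---|---|---|
| elm | 0.80 M | 0.60 equiv | run made earlier |  |
| alder | 0.80 M | 2.4 equiv | run made earlier |  |
| flask | 0.80 M | 1.20 equiv |  | 2.5 h |

| run | time / min | target / % | substrate / % |
|---|---|---|---|
| elm | 40.0 | 21.2 | 65.4 |
| elm | 50.0 | 25.7 | 60.0 |
| elm | 60.0 | 28.8 | 56.4 |
| elm | 90.0 | 38.2 | 46.2 |
| alder | 40.0 | 17.8 | 39.0 |
| alder | 50.0 | 21.4 | 33.6 |
| alder | 60.0 | 23.7 | 29.3 |
| alder | 90.0 | 29.1 | 24.0 |

(scatter of a reading: 0.5 percentage points)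

- the best time, 2.5 h at the latest, for target
- the amount of target, in percent of the substrate charged, at that time

The runs refuse both. At 40.0 min, alder with 2.4 equiv holds 17.8 % target against 21.2 % in elm with 0.60 equiv, and alder's free substrate is down by 61.0 % of its charge.

So my bench rule drops partner: divide the rise of target by the time and by the mean of the first and last [substrate], replacing the curve by its mean. Alder gives 0.00717 min⁻¹, the feed constant, a pseudo-first-order constant for target made per free substrate. Elm gives 0.00609 min⁻¹, less than alder. The border shows in a ratio that I watch against one, free substrate gone per equivalent of partner charged: at 90.0 min it is 0.897 in elm and 0.317 in alder.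

The flask's 1.20 equiv is the geometric mean of the two charges, so I take the mean of the two runs as its curve: substrate 52.2 % at 40.0 min and 35.1 % at 90.0 min, where its ratio is 0.541, lower than elm's. Holding that last substrate flat to 2.5 h gives me 50.3 %. Both runs still climb at their last reading, so I take the limit as best time.

The forecast gives 46 % at 2.5 h, less than my figure, and says of the time: “Target shows no sign of decay, so the best time is the limit”. The flask gives 51.3 % at 2.50 h.

    substrate ⇌ tautomer (K = 1.60, k = 0.450 h⁻¹)
    substrate + partner ⇌ isomer of the product (K = 1.50 L mol⁻¹, k = 0.830 L mol⁻¹ h⁻¹)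
    partner + tautomer → target (k = 54.0 L mol⁻¹ h⁻¹)
    partner + target ⇌ idle adduct, settled at all times (K = 2.10 L mol⁻¹)

At 0.860 h tautomer has a half-life of 1.7 min against partner, far shorter than the 1.8 h of substrate on the forward step to isomer of the product. At that time tautomer is made 1.00 times as fast as it is used up, each step taken net, and it stands at 0.911 % at 2.50 h. From 1.25 h to 2.50 h, the feed constant on the flask's mean substrate gives 18 percentage points; target rose 18 points. In a flask like this one but with 0.480 equiv, whose ratio reaches 1.33 at 2.50 h, the constant on the mean of charge and final substrate gives 73.3 %, but 1.1 % of its partner charge remains free, with 16.7 % tautomer and 42.6 % target.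

All runs are simulated for an exercise; scatter was added.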